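(Readings and results stem from a simulated flask with made-up constants; the scatter is artificial.)

| setting | alder | larch | flask |
|---|---|---|---|
| J | 1.8 M | 1.8 M | 1.8 M |
| Q | 1.8 M | 1.8 M | 1.8 M |
| X | 140 mM (held) | 140 mM (held) | 140 mM (held) |
| Z | 9 mM | 18 mM | 9.0 mM |
| remark | the very flask that is asked about, followed so far | run made earlier |  |
| time |  |  | 8.0 h |

- alder (time / min: D / %, E / %, J / %): 8.00: 1.4, 0.6, 49.3; 15.0: 3.1, 2.1, 47.1; 25.0: 6.2, 2.7, 45.7; 30.0: 7.5, 3.1, 44.9; 40.0: 10.0, 4.0, 43.7; 50.0: 12.8, 4.6, 41.2; 60.0: 14.3, 6.1, 39.4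
- larch (time / h: D / %, E / %, J / %): 0.417: 8.5, 3.2, 44.3; 0.667: 12.3, 5.1, 40.6; 1.00: 19.0, 7.1, 36.7; 1.50: 28.0, 11.5, 30.4; 2.50: 43.8, 17.6, 18.9; 4.00: 61.0, 25.0, 7.6; 6.00: 69.4, 28.5, 1.4

(scatter of a reading: 0.3 percentage points)

- Z is single-handed; J and Q are mirror images of each other, charged as a racemate, each of them at the stated concentration
- the earlier runs were read with a standard deviation of 0.3 percentage points
- at the start none of X is in solution

- D present at 8.0 h, in percent of the J and Q together charged
- E present at 8.0 h, in percent of the J and Q together charged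

The leftover S, J and Q together, tells how far a flask has run. In larch at 4.00 h, J reads 7.6%, about half of what D and E leave, so S is counted as two J readings. Dissolved X is replaced in proportion to its shortfall below saturation and used in proportion to its own amount, Z and S. Balancing the two gives a rate V·S/(K+S), which integrates to K·ln(1/S) + 1 − S = V·t, with S as a fraction of the charge. Two larch readings give K = 33.4% and V = 0.369 h⁻¹. K scales inversely with Z, so alder, with half the Z of larch, has as its crossover leftover, the S at which the rate is V/2, 66.8%. Alder's reading at 60.0 min then returns V = 0.371 h⁻¹, close to the value from larch. At 8.0 h this reckoning leaves S = 4.95%. The selectivity, D's share of product, reads 70.9% in larch, so D comes to 67.4% and E to 27.7%.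

The forecast, resting on "a gas-transfer limit", gives 67.2% D and 27.5% E, slightly less D than this reckoning.

The flask gives 68.6% D and 27.5% E, with S at 3.95%.

    J ⇌ Q (k = 0.00338 s⁻¹)
    L + Z + Q → Z + E (k = 0.0784 M⁻² s⁻¹)
    L → G (k = 3.91 × 10⁻⁵ s⁻¹)
    X ⇌ L, rate k4*(csat - [L]) (kL = 0.00259 s⁻¹)
    L + Z + J → Z + D (k = 0.198 M⁻² s⁻¹)

L, the dissolved X, is made 1.05 times as fast as it is used at 8.00 h in the flask. A neighbouring flask holds 0.0036 M of Z, which scales the crossover leftover to 167%. With the same V, the reckoning for that neighbouring flask leaves S at 26.5% at 8.0 h and gives D as 52.1%. The neighbouring flask itself holds S at 23.9%, with D at 54.4% and E at 21.7%.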